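The side-chain acyloin is cut between its ketone carbon (C-5') and its carbinol carbon (C-6'). A thiamine diphosphate (ThDP)-dependent 2-oxo acid decarboxylase, run as a carboligase, joins a 2-oxo acid that already carries the complete (3R)-8-hydroxy-6-methoxy-3,4-dihydroisocoumarin ring with octanal. Loss of CO2 unmasks an enzyme-bound acyl anion, which adds to the aldehyde, forms the C-5'–C-6' bond, sets the (6'R)-carbinol and releases the unprotected α-hydroxy ketone in one operation. The step exploits the vicinal C=O/CH–OH pair of the chain on C-3 of the lactone ring, the native product type of this enzyme class. The precursor, an α-keto ester hydrolysed in the same flask, comes from C–H alkylation of 2,4-dimethoxybenzoic acid with an (R)-epoxide, cross-metathesis and redox isomerisation.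

Key step: step 6

Remark: the target is read as (3R)-8-hydroxy-3-[(6R)-6-hydroxy-5-oxotridecyl]-6-methoxyisochroman-1-one (primes mark side-chain atoms). It is assumed that a suitable enzyme for step 6 is found by screening known ThDP-dependent 2-oxo acid decarboxylases of the branched-chain 2-keto acid and pyruvate decarboxylase families and their variants with widened donor pockets.

Step 1
Reactants: 1 racemic 2-(but-3-en-1-yl)oxirane (1,2-epoxy-5-hexene)
Product: 2 (2R)-2-(but-3-en-1-yl)oxirane
Conditions: (R,R)-(salen)Co(OAc) (0.5 mol%; salen = N,N'-bis(3,5-di-tert-butylsalicylidene)cyclohexane-1,2-diamine dianion, trivalent cobalt), H2O (0.55 equiv), neat, 0 °C to rt; distillation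
Reagents that add atoms: none
Why: Jacobsen hydrolytic kinetic resolution, in which the (R,R)-catalyst (the antipode that hydrolyses the (S)-epoxide to the diol) should leave the (R)-epoxide, whose stereocentre becomes C-3 of the target, in high enantiomeric purity.

Step 2
Reactants: 2 (2R)-2-(but-3-en-1-yl)oxirane; 3 2,4-dimethoxybenzoic acid
Product: 5 (3R)-3-(but-3-en-1-yl)-6,8-dimethoxy-3,4-dihydro-1H-isochromen-1-one, via hydroxy acid 4 (not isolated)
Conditions: Pd(OAc)2 (10 mol%), Ac-tLeu-OH (20 mol%), KOAc, HFIP, 40 °C
Reagents that add atoms: none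
Why: Palladium-catalysed carboxylate-directed ortho C–H alkylation of a benzoic acid by an epoxide: cyclopalladation can occur only at C-6 (C-2 carries OMe), the aryl–Pd bond opens the epoxide at its terminal CH2 in an SN2 sense without touching the stereocentre, and hydroxy acid 4 lactonises, so that (R)-2 should give (3R)-5 with the 6,8-dimethoxy pattern.

Step 3
Reactants: 5 (3R)-3-(but-3-en-1-yl)-6,8-dimethoxy-3,4-dihydro-1H-isochromen-1-one
Product: 6 (3R)-3-(but-3-en-1-yl)-8-hydroxy-6-methoxy-3,4-dihydro-1H-isochromen-1-one
Conditions: BCl3 (1.2 equiv), CH2Cl2, −78 to 0 °C; then H2O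
Reagents that add atoms: none
Why: Chelation-controlled ether cleavage, in which BCl3 bridges the lactone carbonyl and the peri 8-OMe in a six-membered chelate and chloride removes only that methyl group, while the 6-OMe, the lactone and the terminal alkene should be left alone.

Step 4
Reactants: 6 (3R)-3-(but-3-en-1-yl)-8-hydroxy-6-methoxy-3,4-dihydro-1H-isochromen-1-one; 7 methyl 2-hydroxybut-3-enoate (racemic, methyl vinylglycolate)
Product: 8 methyl (3E)-2-hydroxy-6-[(3R)-8-hydroxy-6-methoxy-1-oxo-3,4-dihydro-1H-isochromen-3-yl]hex-3-enoate (both C-2 epimers)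
Conditions: second-generation Hoveyda–Grubbs catalyst, (H2IMes)Cl2Ru(=CH-C6H4-2-OiPr) (5 mol%), 7 (4 equiv), CH2Cl2, 40 °C
Reagents that add atoms: none
Why: Olefin cross-metathesis between the terminal alkene of 6 and the vinyl group of 7 with loss of ethene; the ruthenium carbene tolerates phenol, lactone and secondary alcohol, and neither the C-2 configuration nor the alkene geometry matters because step 5 erases both.

Step 5
Reactants: 8 methyl (3E)-2-hydroxy-6-[(3R)-8-hydroxy-6-methoxy-1-oxo-3,4-dihydro-1H-isochromen-3-yl]hex-3-enoate
Product: 9 methyl 6-[(3R)-8-hydroxy-6-methoxy-1-oxo-3,4-dihydro-1H-isochromen-3-yl]-2-oxohexanoate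
Conditions: CpRu(PPh3)2Cl (5 mol%, Cp = cyclopentadienyl), Et3NH·PF6 (10 mol%), dioxane, 100 °C
Reagents that add atoms: none
Why: Ruthenium-catalysed redox isomerisation of a secondary allylic alcohol (alkoxide formation, β-hydride elimination to the coordinated enone, hydride return to the β-carbon, protonation), which should deliver the saturated α-keto ester without an external oxidant that could attack the phenol.

Step 6
Reactants: 9 methyl 6-[(3R)-8-hydroxy-6-methoxy-1-oxo-3,4-dihydro-1H-isochromen-3-yl]-2-oxohexanoate; 10 octanal
Product: 12 (3R)-8-hydroxy-3-[(6R)-6-hydroxy-5-oxotridecyl]-6-methoxy-3,4-dihydro-1H-isochromen-1-one, via 2-oxo acid 11 (not isolated)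
Conditions: pig liver esterase, KH2PO4/K2HPO4 buffer (pH 7.5), DMSO (10% v/v), 30 °C; then ThDP-dependent 2-oxo acid decarboxylase (branched-chain 2-keto acid decarboxylase type, used as carboligase), ThDP, MgSO4, 10 (5 equiv), pH 6.8, 30 °C
Reagents that add atoms: none
Why: The esterase first frees the 2-oxo acid 11; the C-2 ylide of enzyme-bound ThDP adds to its keto group, CO2 is lost, and the resulting enamine (Breslow intermediate, an acyl anion equivalent of the whole isocoumarinyl-pentanoyl unit) attacks the carbonyl carbon of octanal, after which the ThDP adduct collapses to the α-hydroxy ketone. The closest known reaction type is the decarboxylative carboligation of 2-oxo acids with aldehydes by ThDP-dependent decarboxylases, as in the formation of (R)-phenylacetylcarbinol. No ring is closed. The new C-6' stereocentre is set by the enzyme: the active site of this (R)-selective class leaves the acceptor side chain only the substrate channel, so that the enamine should reach the si face of octanal and give the (R)-carbinol, while the remote C-3 centre is untouched. The step needs donor/acceptor chemoselectivity, which the 2-oxo carboxylate of 11 secures, because only this partner enters the cycle by irreversible decarboxylation, whereas octanal, a poor donor for a decarboxylase, is present in excess as acceptor and so also outruns protonation of the enamine to the aldehyde. The near-neutral pH should keep the lactone closed and prevent epimerisation or ketol shift of the acyloin.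

Compound list
1 | racemic 2-(but-3-en-1-yl)oxirane | C=CCCC1CO1 | starting material
2 | (2R)-2-(but-3-en-1-yl)oxirane | C=CCC[C@@H]1CO1 | intermediate
3 | 2,4-dimethoxybenzoic acid | COc1ccc(C(=O)O)c(OC)c1 | starting material
4 | 2-[(2R)-2-hydroxyhex-5-en-1-yl]-4,6-dimethoxybenzoic acid (not isolated) | C=CCC[C@@H](O)Cc1cc(OC)cc(OC)c1C(=O)O | intermediate
5 | (3R)-3-(but-3-en-1-yl)-6,8-dimethoxy-3,4-dihydro-1H-isochromen-1-one | C=CCC[C@@H]1Cc2cc(OC)cc(OC)c2C(=O)O1 | intermediate
6 | (3R)-3-(but-3-en-1-yl)-8-hydroxy-6-methoxy-3,4-dihydro-1H-isochromen-1-one | C=CCC[C@@H]1Cc2cc(OC)cc(O)c2C(=O)O1 | intermediate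
7 | methyl 2-hydroxybut-3-enoate (racemic) | C=CC(O)C(=O)OC | starting material
8 | methyl (3E)-2-hydroxy-6-[(3R)-8-hydroxy-6-methoxy-1-oxo-3,4-dihydro-1H-isochromen-3-yl]hex-3-enoate (C-2 epimers) | COC(=O)C(O)/C=C/CC[C@@H]1Cc2cc(OC)cc(O)c2C(=O)O1 | intermediate
9 | methyl 6-[(3R)-8-hydroxy-6-methoxy-1-oxo-3,4-dihydro-1H-isochromen-3-yl]-2-oxohexanoate | COC(=O)C(=O)CCCC[C@@H]1Cc2cc(OC)cc(O)c2C(=O)O1 | intermediate
10 | octanal | CCCCCCCC=O | starting material
11 | 6-[(3R)-8-hydroxy-6-methoxy-1-oxo-3,4-dihydro-1H-isochromen-3-yl]-2-oxohexanoic acid (not isolated) | OC(=O)C(=O)CCCC[C@@H]1Cc2cc(OC)cc(O)c2C(=O)O1 | intermediate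
12 | (3R)-8-hydroxy-3-[(6R)-6-hydroxy-5-oxotridecyl]-6-methoxy-3,4-dihydro-1H-isochromen-1-one | CCCCCCC[C@@H](O)C(=O)CCCC[C@@H]1Cc2cc(OC)cc(O)c2C(=O)O1 | target

Total step count: 6. Longest linear sequence: 6 steps (1 to 12); 3, 7 and 10 are bought.

Steps most likely to fail

Step 6. The bulky donor may bind poorly so that decarboxylation stalls, the enzyme-bound enamine may be protonated and released as the aldehyde instead of adding to octanal, and facial discrimination on a linear aliphatic acceptor may be incomplete. The fallback sets out from 9 and comes back at 12, using small-molecule umpolung in place of the enzyme. 9 is hydrolysed with pig liver esterase alone and the 2-oxo acid 11 is isolated by acidification and extraction. 11 and octanal 10 are then heated with 3-benzyl-5-(2-hydroxyethyl)-4-methylthiazolium chloride and Et3N in EtOH (thiazolium-catalysed decarboxylative cross-acyloin condensation through the same kind of Breslow intermediate). This should give the acyloin as a mixture of C-6' epimers, (3R)-8-hydroxy-3-(6-hydroxy-5-oxotridecyl)-6-methoxy-3,4-dihydro-1H-isochromen-1-one F1. The two diastereomers are separated by preparative HPLC on a polysaccharide chiral phase; (3R)-8-hydroxy-3-[(6S)-6-hydroxy-5-oxotridecyl]-6-methoxy-3,4-dihydro-1H-isochromen-1-one F2 is set aside and the (6'R)-epimer is 12. This fallback keeps the same bond construction but gives up catalyst control at C-6' in favour of separation.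

Step 2. The terminal alkene of the epoxide may compete for the arylpalladium intermediate (Heck-type insertion, reduction to zerovalent palladium and loss of turnover), or the carboxylate may open the epoxide by O-alkylation. The fallback sets out from 2 and comes back at 5, building the ring from an aryl nucleophile. Commercial 1-bromo-3,5-dimethoxybenzene (COc1cc(Br)cc(OC)c1) is converted with Mg in THF into (3,5-dimethoxyphenyl)magnesium bromide F3, which should open 2 at its terminal carbon under CuI catalysis (−30 to 0 °C) to give (2R)-1-(3,5-dimethoxyphenyl)hex-5-en-2-ol F4. Oxa-Pictet–Spengler cyclisation with dimethoxymethane and BF3·OEt2 (CH2Cl2, 0 °C) closes the ring ortho to the side chain to give (3R)-3-(but-3-en-1-yl)-6,8-dimethoxy-3,4-dihydro-1H-isochromene F5. Benzylic oxidation of C-1 with pyridinium chlorochromate, [C5H5NH][CrO3Cl], in refluxing CH2Cl2 should then give 5.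

Step 5. β-Hydride elimination from the ester-substituted carbinol may be slow, the double bond may migrate along the chain away from the carbinol, or the α-keto ester may condense with itself at 100 °C. The fallback sets out from 8 and comes back at 9, separating reduction and oxidation. Hydrogenation (H2, Pd/C, EtOAc, rt) should give methyl 2-hydroxy-6-[(3R)-8-hydroxy-6-methoxy-1-oxo-3,4-dihydro-1H-isochromen-3-yl]hexanoate F6. Dess–Martin periodinane (NaHCO3, CH2Cl2, 0 °C) then oxidises the α-hydroxy ester to 9; the phenol, hydrogen-bonded to and deactivated by the lactone carbonyl, should survive the short exposure.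

Further compounds
F1 | step 6 | (3R)-8-hydroxy-3-(6-hydroxy-5-oxotridecyl)-6-methoxy-3,4-dihydro-1H-isochromen-1-one (C-6' epimers) | CCCCCCCC(O)C(=O)CCCC[C@@H]1Cc2cc(OC)cc(O)c2C(=O)O1
F2 | step 6 | (3R)-8-hydroxy-3-[(6S)-6-hydroxy-5-oxotridecyl]-6-methoxy-3,4-dihydro-1H-isochromen-1-one | CCCCCCC[C@H](O)C(=O)CCCC[C@@H]1Cc2cc(OC)cc(O)c2C(=O)O1
F3 | step 2 | (3,5-dimethoxyphenyl)magnesium bromide | COc1cc([Mg]Br)cc(OC)c1
F4 | step 2 | (2R)-1-(3,5-dimethoxyphenyl)hex-5-en-2-ol | C=CCC[C@@H](O)Cc1cc(OC)cc(OC)c1
F5 | step 2 | (3R)-3-(but-3-en-1-yl)-6,8-dimethoxy-3,4-dihydro-1H-isochromene | C=CCC[C@@H]1Cc2cc(OC)cc(OC)c2CO1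
F6 | step 5 | methyl 2-hydroxy-6-[(3R)-8-hydroxy-6-methoxy-1-oxo-3,4-dihydro-1H-isochromen-3-yl]hexanoate (C-2 epimers) | COC(=O)C(O)CCCC[C@@H]1Cc2cc(OC)cc(O)c2C(=O)O1
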